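Find the level at which [starting material] stands in the flask, since the product follows from that level.

solid substrate 0.80 M; gas phase 93 mM (held); time 80 min

    solid substrate ⇌ starting material, rate k1*(cs1 - [starting material]) while solid is left; crystals form when [starting material] > cs1 (cs1 = 37 mM, k1 = 0.0205 min⁻¹)
    gas phase ⇌ dissolved gas, rate k2*(csat - [dissolved gas]) (k2 = 7.17 min⁻¹, csat = 93 mM)
    starting material + dissolved gas → product (k3 = 0.601 M⁻¹ min⁻¹)

- solid substrate is a solid; its amount is given per volume of the solution
- at the start none of the gas is dissolved
- at the start none of the solid substrate is in solution
- run time (flask): 80 min

* amount of product at 80 min, in percent of the solid substrate charged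
* concentration of dissolved gas in solution at 80 min, in percent of saturation

Turn the question round. For [starting material] to stand close to its solubility 37 mM, the dissolution coefficient 0.0205 min⁻¹ would have to exceed by far the constant of its removal. Transfer at 7.17 min⁻¹ keeps [dissolved gas] near 93 mM, so removal is pseudo-first-order, with constant 0.0559 min⁻¹. The dissolution coefficient is instead 0.367 of that.

So reckon by rounds. An empty solution receives 0.758 mM min⁻¹, which removal balances at 13.6 mM. Put that back: dissolving slows to 0.480 mM min⁻¹, and the balance falls to 8.59 mM. Followed to its end, this gives the resting level, the [starting material] at which dissolving equals removal: 9.93 mM, or 26.8 % of solubility.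

The level is approached with time constant 13.1 min, so count product at the resting rate for the run less that lag. This gives y = 4.64 %. Reaction drains [dissolved gas] at 0.00597 min⁻¹, so sat = 99.9 %.

The forecast gives 4.6 % and 99.9 %, holding that “Dissolution is the bottleneck”.

The simulation gives 4.64 % and 99.9 %.

By 8.00 min the flask held [dissolved gas] at >99.9 % of saturation, while [starting material] was still climbing at 0.568 % of the charge. At 80.0 min [starting material] in the flask read 1.24 %, against a resting level of 1.24 %, with 94.1 % still solid. For the neighbour flask with 0.32 M of solid substrate, the same resting level gives 11.6 %. That flask ended at 11.6 %, with 88 % of its charge still there, solid or dissolved.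

(All constants are invented; the result is computed.)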